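In the grey run, left-handed substrate plus left-handed product ends at 49.8%, which is half of the racemic charge, as it should be when the percentages count both substrates together; so left-handed product is measured against the whole charge and not against the left-handed half.

all flasks: left-handed substrate 0.40 M; right-handed substrate 0.40 M; gas 160 mM (held)
- violet: free catalyst 0.047 mol%; run made earlier
- green: free catalyst 0.1 mol%; run made earlier
- grey: free catalyst 0.24 mol%; run made earlier
- zeta: free catalyst 0.2 mol%; time 20 h
- alpha: free catalyst 0.05 mol%; time 40 h

| run | time / h | left-handed product / % | left-handed substrate / % |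
|---|---|---|---|
| violet | 2.00 | 0.4 | 50.5 |
| violet | 4.00 | 0.1 | 49.6 |
| violet | 6.00 | 1.1 | 48.7 |
| violet | 8.00 | 2.8 | 46.7 |
| violet | 10.0 | 3.5 | 46.4 |
| green | 2.00 | 0.6 | 49.4 |
| green | 4.00 | 2.2 | 47.8 |
| green | 6.00 | 4.6 | 45.8 |
| green | 8.00 | 5.8 | 44.0 |
| green | 10.0 | 7.6 | 42.0 |
| grey | 2.00 | 1.9 | 47.8 |
| grey | 4.00 | 3.9 | 46.2 |
| grey | 6.00 | 8.4 | 40.9 |
| grey | 8.00 | 11.4 | 39.2 |
| grey | 10.0 | 14.9 | 34.9 |

(scatter of a reading: 0.5 percentage points)

- free catalyst is single-handed; left-handed substrate and right-handed substrate are mirror images of each other, charged as a racemate, each of them at the stated concentration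
- at the start none of the gas is in solution

1. the flask that ends with the higher amount of left-handed product, in percent of the left-handed substrate and right-handed substrate together charged, or "neither" when 2 percentage points or less lies between them (zeta / alpha / neither)
2. final left-handed product, as a percentage of the left-handed substrate and right-handed substrate together charged, in zeta
3. final left-handed product, as a percentage of the left-handed substrate and right-handed substrate together charged, in alpha

Does the grey curve bend as its substrate goes? It gains 6.5 percentage points from 2.00 h to 6.00 h and 6.5 points from 6.00 h to 10.0 h, while left-handed substrate falls from 47.8% to 34.9%. That is a straight, zero-order line.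

Where does it start? Grey's line, drawn back, meets zero at 0.831 h.

So what do I carry? The slope as a fraction of the charge per hour, scaled to green's loading of 0.1 mol%.

Is it constant? Not quite. Violet reads 0.00824 h⁻¹, give or take 0.00188 h⁻¹; green reads 0.00875 h⁻¹; grey reads 0.00677 h⁻¹, lower than green.

Then zeta? Interpolating between green and grey gives the scaled rate 0.00734 h⁻¹, and so 28.1%.

And alpha, beside violet's loading? The mean of violet and green, 0.00850 h⁻¹, gives 16.6%. I commit to zeta, higher than alpha by more than 2 points.

The forecast, “Treating the loss of left-handed substrate as first order”, said zeta, with 25% and 15%, both lower than my figures.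

The flasks give zeta, with 28.2% in zeta and 19.4% in alpha.

    partner + catalyst intermediate A → free catalyst + left-handed product (k = 4.80 M⁻¹ min⁻¹)
    partner + catalyst intermediate B → free catalyst + right-handed product (k = 1.70 M⁻¹ min⁻¹)
    gas ⇌ partner, rate k3*(csat - [partner]) (kL = 0.00420 min⁻¹)
    partner → decomposed reagent (k = 0.00290 min⁻¹)
    free catalyst + right-handed substrate ⇌ catalyst intermediate B (K = 1.20 M⁻¹, k = 470 M⁻¹ min⁻¹)
    free catalyst + left-handed substrate ⇌ catalyst intermediate A (K = 25.0 M⁻¹, k = 420 M⁻¹ min⁻¹)

In zeta, gas passed into partner, which stood at 0.0646 M after 10.0 h and 0.0663 M after 20.0 h, while catalyst intermediate A, the resting state, held 83.0% and then 74.4% of the catalyst. Left-handed product meanwhile rose from 13.3% to 28.2%. The scaled rate 0.00734 h⁻¹ gives 10.5% for zeta's neighbour read at 8.0 h, and that flask holds 10.2%. Alpha's result scales to 0.00991 h⁻¹, higher than 0.00734 h⁻¹, with partner at 0.0851 M after 40.0 h.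

The earlier runs and the new flask are calculated from invented constants; the scatter is artificial.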